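**Retrosynthetic overview**
1. Target 16 ⇒ ammonolysis of triacetate 15 ⇒ Mitsunobu O‑prenylation of 4'‑phenol 13. The prenyl ether is put on late because it would not survive debenzylation or acid.
2. 13 ⇒ protecting-group exchange (Bn → Ac, then tBu off) from flavonol 10. Ring C, the only ring built, comes from Algar–Flynn–Oyamada oxidative cyclisation of 2'‑hydroxychalcone 8.
3. 8 ⇒ Claisen–Schmidt aldol condensation (Cα–Cβ bond) of acetophenone 5 with 4‑tert‑butoxybenzaldehyde 6. Rings A and B are bought.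
4. 5 ⇒ phloroacetophenone 1 by 4,6‑di‑O‑benzylation, Elbs para‑hydroxylation and selective O‑methylation. This fixes the 6‑OMe (not 8‑OMe) regiochemistry.

Assumption: the target has no stereocentre and no stereogenic double bond, so it is achiral and no enantiocontrol is needed. The stereo-elements met on the way (E‑alkene of 8, racemic 7 and 9) disappear again.

**Step 1**
Reactants: 1 2',4',6'‑trihydroxyacetophenone
Product: 2 1‑[2,4‑bis(benzyloxy)‑6‑hydroxyphenyl]ethan‑1‑one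
Conditions: BnBr (2.1 equiv), K2CO3 (2.2 equiv), DMF, 60 °C
Reagents that add atoms: benzyl bromide, BrCc1ccccc1
Why: In this Williamson ether synthesis the 4‑OH and one of the two equivalent ortho‑OH groups are alkylated, while the last ortho‑OH is hydrogen-bonded to the acetyl C=O and stays free with two equivalents of halide.

**Step 2**
Reactants: 2 1‑[2,4‑bis(benzyloxy)‑6‑hydroxyphenyl]ethan‑1‑one
Product: 4 1‑[2,4‑bis(benzyloxy)‑3,6‑dihydroxyphenyl]ethan‑1‑one, via potassium aryl sulfate 3 (not isolated)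
Conditions: K2S2O8 (1.2 equiv), 2 M aq NaOH–pyridine, 10–20 °C, 24 h, N2; HCl to pH 5, extract and recycle unreacted 2; then 2 M HCl, toluene, 75 °C, 1 h
Reagents that add atoms: potassium peroxodisulfate, [K+].[K+].[O-]S(=O)(=O)OOS(=O)(=O)[O-]
Why: In this Elbs persulfate oxidation the phenoxide attacks the peroxide oxygen through C‑3, the only carbon para to the free OH, and acid then hydrolyses sulfate 3 with S–O cleavage while the benzyl ethers survive both stages.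

**Step 3**
Reactants: 4 1‑[2,4‑bis(benzyloxy)‑3,6‑dihydroxyphenyl]ethan‑1‑one
Product: 5 1‑[2,4‑bis(benzyloxy)‑6‑hydroxy‑3‑methoxyphenyl]ethan‑1‑one
Conditions: MeI (1.05 equiv), K2CO3 (1.1 equiv), acetone, reflux, N2
Reagents that add atoms: iodomethane, CI
Why: This Williamson methylation is chemoselective because the new 3‑OH is an ordinary phenol whereas the 6‑OH is chelated to the ketone and far less nucleophilic, so one equivalent of MeI reacts only at O‑3.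

**Step 4 (key C–C bond)**
Reactants: 5 1‑[2,4‑bis(benzyloxy)‑6‑hydroxy‑3‑methoxyphenyl]ethan‑1‑one; 6 4‑tert‑butoxybenzaldehyde
Product: 8 (E)‑1‑[2,4‑bis(benzyloxy)‑6‑hydroxy‑3‑methoxyphenyl]‑3‑(4‑tert‑butoxyphenyl)prop‑2‑en‑1‑one, via racemic aldol adduct 7 (not isolated)
Conditions: 50 % aq KOH, EtOH–THF, rt, 48 h; AcOH to pH 6
Reagents that add atoms: none
Why: In this Claisen–Schmidt crossed aldol condensation only ketone 5 can enolise and only aldehyde 6 is a good acceptor, and aldol 7 loses water by E1cB to the thermodynamically preferred E‑enone, which erases its transient stereocentre.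

**Step 5**
Reactants: 8 (E)‑2'‑hydroxychalcone from step 4
Product: 10 5,7‑bis(benzyloxy)‑2‑(4‑tert‑butoxyphenyl)‑3‑hydroxy‑6‑methoxy‑4H‑chromen‑4‑one, via trans‑dihydroflavonol 9 (not isolated)
Conditions: 30 % H2O2, 2 M aq NaOH, MeOH–THF, 0 °C → rt; AcOH quench
Reagents that add atoms: hydrogen peroxide, OO
Why: In this Algar–Flynn–Oyamada reaction alkaline peroxide oxygenates Cα while the 2'‑phenoxide closes the six-membered ring at the benzylic Cβ (favoured by the p‑alkoxy B ring and low temperature), and 9 is dehydrogenated in the same medium, so both of its stereocentres vanish and the ethers stay intact.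

**Step 6**
Reactants: 10 5,7‑di‑O‑benzyl flavonol from step 5
Product: 11 2‑(4‑tert‑butoxyphenyl)‑3,5,7‑trihydroxy‑6‑methoxy‑4H‑chromen‑4‑one
Conditions: H2 (1 atm), 10 % Pd/C, THF–MeOH, rt
Reagents that add atoms: none
Why: Catalytic hydrogenolysis removes both aryl benzyl ethers, while the tert‑butyl and methyl ethers and the vinylogous-ester C2=C3 bond of the flavonol are inert at 1 atm.

**Step 7**
Reactants: 11 2‑(4‑tert‑butoxyphenyl)‑3,5,7‑trihydroxy‑6‑methoxy‑4H‑chromen‑4‑one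
Product: 12 2‑(4‑tert‑butoxyphenyl)‑6‑methoxy‑4‑oxo‑4H‑chromene‑3,5,7‑triyl triacetate
Conditions: Ac2O (excess), pyridine, DMAP (cat.), rt → 40 °C
Reagents that add atoms: acetic anhydride, CC(=O)OC(C)=O
Why: DMAP-catalysed O‑acylation esterifies all three hydroxyls, including the chelated 5‑OH, and gives protecting groups that can later be removed without acid or hydrogen.

**Step 8**
Reactants: 12 triacetate from step 7
Product: 13 2‑(4‑hydroxyphenyl)‑6‑methoxy‑4‑oxo‑4H‑chromene‑3,5,7‑triyl triacetate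
Conditions: TFA–CH2Cl2 (1:4), 0 °C → rt, 1–2 h; evaporate with toluene
Reagents that add atoms: none
Why: Acidolysis of the aryl tert‑butyl ether (E1 loss of the tert‑butyl cation as isobutene) frees only the 4'‑OH, because aryl acetates and the methyl ether are stable to anhydrous TFA.

**Step 9**
Reactants: 13 4'‑phenol triacetate from step 8; 14 3‑methylbut‑2‑en‑1‑ol (prenol)
Product: 15 6‑methoxy‑2‑{4‑[(3‑methylbut‑2‑en‑1‑yl)oxy]phenyl}‑4‑oxo‑4H‑chromene‑3,5,7‑triyl triacetate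
Conditions: PPh3 (1.5 equiv), DIAD (1.5 equiv), THF, 0 °C → rt
Reagents that add atoms: none
Why: In this Mitsunobu etherification the only acidic OH (4'‑OH) displaces Ph3P=O from the primary prenyloxyphosphonium ion by SN2 at C‑1 under essentially neutral conditions, so the acetates stay in place.

**Step 10**
Reactants: 15 4'‑O‑prenyl triacetate from step 9
Product: 16 3,5,7‑trihydroxy‑6‑methoxy‑4'‑prenyloxyflavone (target)
Conditions: 7 M NH3 in MeOH, 0 °C → rt, argon; evaporate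
Reagents that add atoms: none
Why: Ammonolysis cleaves the three activated aryl and enol acetates under mild, non-acidic, non-reductive conditions, which the acid- and hydrogenation-sensitive aryl prenyl ether tolerates.

**Compound list**
1 | 2',4',6'‑trihydroxyacetophenone | CC(=O)c1c(O)cc(O)cc1O | starting material
2 | 1‑[2,4‑bis(benzyloxy)‑6‑hydroxyphenyl]ethan‑1‑one | CC(=O)c1c(O)cc(OCc2ccccc2)cc1OCc1ccccc1 | intermediate
3 | potassium 3‑acetyl‑2,6‑bis(benzyloxy)‑4‑hydroxyphenyl sulfate (not isolated) | CC(=O)c1c(O)cc(OCc2ccccc2)c(OS(=O)(=O)[O-])c1OCc1ccccc1.[K+] | intermediate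
4 | 1‑[2,4‑bis(benzyloxy)‑3,6‑dihydroxyphenyl]ethan‑1‑one | CC(=O)c1c(O)cc(OCc2ccccc2)c(O)c1OCc1ccccc1 | intermediate
5 | 1‑[2,4‑bis(benzyloxy)‑6‑hydroxy‑3‑methoxyphenyl]ethan‑1‑one | CC(=O)c1c(O)cc(OCc2ccccc2)c(OC)c1OCc1ccccc1 | intermediate
6 | 4‑tert‑butoxybenzaldehyde | CC(C)(C)Oc1ccc(C=O)cc1 | starting material
7 | 1‑[2,4‑bis(benzyloxy)‑6‑hydroxy‑3‑methoxyphenyl]‑3‑(4‑tert‑butoxyphenyl)‑3‑hydroxypropan‑1‑one (racemic, not isolated) | CC(C)(C)Oc1ccc(C(O)CC(=O)c2c(O)cc(OCc3ccccc3)c(OC)c2OCc2ccccc2)cc1 | intermediate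
8 | (E)‑1‑[2,4‑bis(benzyloxy)‑6‑hydroxy‑3‑methoxyphenyl]‑3‑(4‑tert‑butoxyphenyl)prop‑2‑en‑1‑one | CC(C)(C)Oc1ccc(/C=C/C(=O)c2c(O)cc(OCc3ccccc3)c(OC)c2OCc2ccccc2)cc1 | intermediate
9 | (±)‑trans‑5,7‑bis(benzyloxy)‑2‑(4‑tert‑butoxyphenyl)‑3‑hydroxy‑6‑methoxychroman‑4‑one (racemic, one enantiomer drawn, not isolated) | CC(C)(C)Oc1ccc(cc1)[C@@H]1[C@H](C(=O)c2c(OCc3ccccc3)c(OC)c(OCc3ccccc3)cc2O1)O | intermediate
10 | 5,7‑bis(benzyloxy)‑2‑(4‑tert‑butoxyphenyl)‑3‑hydroxy‑6‑methoxy‑4H‑chromen‑4‑one | COc1c(OCc2ccccc2)cc2oc(-c3ccc(OC(C)(C)C)cc3)c(O)c(=O)c2c1OCc1ccccc1 | intermediate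
11 | 2‑(4‑tert‑butoxyphenyl)‑3,5,7‑trihydroxy‑6‑methoxy‑4H‑chromen‑4‑one | COc1c(O)cc2oc(-c3ccc(OC(C)(C)C)cc3)c(O)c(=O)c2c1O | intermediate
12 | 2‑(4‑tert‑butoxyphenyl)‑6‑methoxy‑4‑oxo‑4H‑chromene‑3,5,7‑triyl triacetate | COc1c(OC(C)=O)cc2oc(-c3ccc(OC(C)(C)C)cc3)c(OC(C)=O)c(=O)c2c1OC(C)=O | intermediate
13 | 2‑(4‑hydroxyphenyl)‑6‑methoxy‑4‑oxo‑4H‑chromene‑3,5,7‑triyl triacetate | COc1c(OC(C)=O)cc2oc(-c3ccc(O)cc3)c(OC(C)=O)c(=O)c2c1OC(C)=O | intermediate
14 | 3‑methylbut‑2‑en‑1‑ol (prenol) | CC(C)=CCO | starting material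
15 | 6‑methoxy‑2‑{4‑[(3‑methylbut‑2‑en‑1‑yl)oxy]phenyl}‑4‑oxo‑4H‑chromene‑3,5,7‑triyl triacetate | COc1c(OC(C)=O)cc2oc(-c3ccc(OCC=C(C)C)cc3)c(OC(C)=O)c(=O)c2c1OC(C)=O | intermediate
16 | 3,5,7‑trihydroxy‑6‑methoxy‑4'‑prenyloxyflavone | COc1c(O)cc2oc(-c3ccc(OCC=C(C)C)cc3)c(O)c(=O)c2c1O | target

**Total step count:** 10. **Longest linear sequence:** 10 (1 → 16; 6 and 14 are bought).

**Three steps most likely to fail**

Step 2 (Elbs oxidation). The yield is usually modest, tar forms, and the dibenzyl ether dissolves poorly in aqueous base. The fallback sets out from 2 and comes back at 4. Phenol 2 is oxidised with Fremy's salt (potassium nitrosodisulfonate, KH2PO4 buffer, acetone–water, rt). This Teuber oxidation gives the p‑quinone whenever the para position is free, here 2‑acetyl‑3,5‑bis(benzyloxy)‑1,4‑benzoquinone F1. The quinone is reduced with aqueous Na2S2O4 in EtOAc to hydroquinone 4.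

Step 5 (Algar–Flynn–Oyamada). 6'‑Alkoxy‑2'‑hydroxychalcones can divert to aurones by five-membered ring closure. The fallback sets out from 8 and comes back at 10, and it separates ring closure from oxygenation.
- Oxa‑Michael cyclisation (NaOAc, EtOH, reflux) gives racemic 5,7‑bis(benzyloxy)‑2‑(4‑tert‑butoxyphenyl)‑6‑methoxychroman‑4‑one F2.
- Dehydrogenation with I2 in pyridine at 90 °C is acid-free, so the tert‑butyl ether is safe. It gives 5,7‑bis(benzyloxy)‑2‑(4‑tert‑butoxyphenyl)‑6‑methoxy‑4H‑chromen‑4‑one F3.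
- Dimethyldioxirane in acetone–CH2Cl2 at 0 °C epoxidises the enol-ether double bond to 5,7‑bis(benzyloxy)‑2‑(4‑tert‑butoxyphenyl)‑2,3‑epoxy‑6‑methoxychroman‑4‑one F4. This isomerises on silica gel to flavonol 10.

Step 9 (Mitsunobu prenylation beside three acetates). Acetyl transfer to the 4'‑phenoxide would scramble the position of the prenyl group. The fallback sets out from 11 and comes back at 16. It swaps the ester type and uses a halide alkylation.
- PivCl, pyridine and DMAP at 50 °C give 2‑(4‑tert‑butoxyphenyl)‑6‑methoxy‑4‑oxo‑4H‑chromene‑3,5,7‑triyl tris(2,2‑dimethylpropanoate) F5.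
- TFA–CH2Cl2 gives 2‑(4‑hydroxyphenyl)‑6‑methoxy‑4‑oxo‑4H‑chromene‑3,5,7‑triyl tris(2,2‑dimethylpropanoate) F6.
- The migration-resistant pivalates allow Williamson alkylation with prenyl bromide and K2CO3 in acetone at rt. This gives 6‑methoxy‑2‑{4‑[(3‑methylbut‑2‑en‑1‑yl)oxy]phenyl}‑4‑oxo‑4H‑chromene‑3,5,7‑triyl tris(2,2‑dimethylpropanoate) F7.
- NaOMe in MeOH under argon, followed by an NH4Cl quench, gives 16.

**Further compounds**
F1 | step 2 | 2‑acetyl‑3,5‑bis(benzyloxy)‑1,4‑benzoquinone | CC(=O)C1=C(OCc2ccccc2)C(=O)C(OCc2ccccc2)=CC1=O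
F2 | step 5 | 5,7‑bis(benzyloxy)‑2‑(4‑tert‑butoxyphenyl)‑6‑methoxychroman‑4‑one (racemic) | COc1c(OCc2ccccc2)cc2OC(c3ccc(OC(C)(C)C)cc3)CC(=O)c2c1OCc1ccccc1
F3 | step 5 | 5,7‑bis(benzyloxy)‑2‑(4‑tert‑butoxyphenyl)‑6‑methoxy‑4H‑chromen‑4‑one | COc1c(OCc2ccccc2)cc2oc(-c3ccc(OC(C)(C)C)cc3)cc(=O)c2c1OCc1ccccc1
F4 | step 5 | 5,7‑bis(benzyloxy)‑2‑(4‑tert‑butoxyphenyl)‑2,3‑epoxy‑6‑methoxychroman‑4‑one (racemic) | COc1c(OCc2ccccc2)cc2OC3(c4ccc(OC(C)(C)C)cc4)OC3C(=O)c2c1OCc1ccccc1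
F5 | step 9 | 2‑(4‑tert‑butoxyphenyl)‑6‑methoxy‑4‑oxo‑4H‑chromene‑3,5,7‑triyl tris(2,2‑dimethylpropanoate) | COc1c(OC(=O)C(C)(C)C)cc2oc(-c3ccc(OC(C)(C)C)cc3)c(OC(=O)C(C)(C)C)c(=O)c2c1OC(=O)C(C)(C)C
F6 | step 9 | 2‑(4‑hydroxyphenyl)‑6‑methoxy‑4‑oxo‑4H‑chromene‑3,5,7‑triyl tris(2,2‑dimethylpropanoate) | COc1c(OC(=O)C(C)(C)C)cc2oc(-c3ccc(O)cc3)c(OC(=O)C(C)(C)C)c(=O)c2c1OC(=O)C(C)(C)C
F7 | step 9 | 6‑methoxy‑2‑{4‑[(3‑methylbut‑2‑en‑1‑yl)oxy]phenyl}‑4‑oxo‑4H‑chromene‑3,5,7‑triyl tris(2,2‑dimethylpropanoate) | COc1c(OC(=O)C(C)(C)C)cc2oc(-c3ccc(OCC=C(C)C)cc3)c(OC(=O)C(C)(C)C)c(=O)c2c1OC(=O)C(C)(C)C
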